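**Plan**
- The target is (6R,6'R)-ε,ε-carotene (all-E). It is C2-symmetric: two identical halves (the 2,6,6-trimethylcyclohex-2-enyl ring plus chain carbons C7 to C14) sit on either side of the two-carbon unit C15=C15', so this unit can enter as ethyne between two C14 aldehyde carbons.
- Retrosynthesis: C15=C15' goes back to an alkyne, and C7=C8 and C7'=C8' go back to a two-fold dehydration of a C40 alkyne-14,14'-diol. The diol is cut at C14–C15 and C14'–C15' into two C19 trienals and ethyne bis(magnesium bromide).
- The C19 trienal is cut at C12–C13 and C10–C11 (enol ether condensations) and at C9–C10 (Darzens carbon), which leads back to (R)-α-ionone.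
- Forward: α-ionone is resolved, the chain grows C13 to C14 to C16 to C19, two C19 units are joined through the C2 dianion, then dehydration, semihydrogenation and Z-to-E isomerisation. No ring is formed anywhere; both rings come from α-ionone.
- Stereochemistry: C6 and C6' (both R) come from resolution of α-ionone through its menthyl carbazone. From step 4 to step 11, C7 is a methylene group, so C6 is not conjugated and not at risk. Alkene geometry comes from thermodynamic control, syn hydrogenation and thermal isomerisation.

Key step: step 10

Assumption: for one enantiomer of 2, the less soluble menthyl carbazone is taken to be the one from (R)-α-ionone; that enantiomer is fixed by checking the crystalline crop.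

Step 1
Reactants: 1 menthyl chloroformate
Product: 2 menthyl carbazate [2-isopropyl-5-methylcyclohexyl hydrazinecarboxylate]
Conditions: N2H4·H2O (3 equiv), Et2O, 0 °C to rt, chloroformate added to the hydrazine
Reagents that add atoms: hydrazine (used as hydrate), NN
Why: Acyl substitution of the chloroformate by excess hydrazine should give the mono-acyl hydrazine, with inverse addition suppressing double acylation and the menthyl stereocentres untouched.

Step 2
Reactants: 3 racemic α-ionone; 2 menthyl carbazate (the enantiomer whose 6R carbazone crystallises)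
Product: 4 menthyl carbazone of (R)-α-ionone (E at C=N; the 6R diastereomer after fractional crystallisation)
Conditions: EtOH, NaOAc, AcOH (cat.), reflux; fractional crystallisation from aq. EtOH to constant rotation
Reagents that add atoms: none
Why: Carbazone formation (condensation of the ketone with the acyl hydrazine) gives two diastereomers that differ only at C6 of the ionone part, so a classical resolution by crystallisation should select, not create, the 6R configuration while the 6S diastereomer stays in the mother liquor.

Step 3
Reactants: 4 menthyl carbazone of (R)-α-ionone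
Product: 5 (R)-α-ionone
Conditions: 2 M aq. H2SO4, petroleum ether, two-phase, 40 °C
Reagents that add atoms: water, O
Why: Acid hydrolysis of the acylhydrazone C=N bond in a two-phase system should pull the freed ketone into the organic layer and hold the protonated carbazate in water, and dilute acid at this temperature should neither epimerise C6 nor move the ring double bond.

Step 4
Reactants: 5 (R)-α-ionone; 6 ethyl chloroacetate
Product: 9 (E)-2-methyl-4-[(R)-2,6,6-trimethylcyclohex-2-en-1-yl]but-2-enal (C14 enal), via glycidic ethyl ester 7 (not isolated), via sodium glycidate 8 (not isolated)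
Conditions: NaOEt (solid, added in portions to 5 + 6), toluene, −15 to 0 °C; then NaOH, EtOH/H2O, 0 to 20 °C; then AcOH to pH 5, 40 °C (−CO2)
Reagents that add atoms: sodium hydroxide, [Na+].[OH-] (its atoms stay only in intermediate 8)
Why: Darzens glycidic ester condensation (1,2-addition of the chloroacetate enolate to the ketone, then intramolecular SN2 closure to the epoxide), saponification and decarboxylative opening of the glycidic acid should give a dienol that is protonated at C7 to the conjugated (E)-enal, so C9–C10 is formed, C7 becomes a methylene group and C6 leaves conjugation with its configuration kept, provided the cold and brief alkoxide contact does not remove the γ-proton of 5.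

Step 5
Reactants: 9 C14 enal
Product: 10 (E)-1,1-diethoxy-2-methyl-4-[(R)-2,6,6-trimethylcyclohex-2-en-1-yl]but-2-ene (C14 diethyl acetal)
Conditions: HC(OEt)3 (1.2 equiv), EtOH, p-TsOH·H2O (cat.), 20 °C; NaOEt quench, evaporation
Reagents that add atoms: triethyl orthoformate, CCOC(OCC)OCC
Why: Acid-catalysed acetalisation with the orthoformate as water scavenger is standard for enals and supplies the oxocarbenium precursor, and catalytic acid at room temperature should leave the ring alkene and the plain allylic methine C6 alone.

Step 6
Reactants: 10 C14 diethyl acetal; 11 ethyl vinyl ether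
Product: 13 (2E,4E)-4-methyl-6-[(R)-2,6,6-trimethylcyclohex-2-en-1-yl]hexa-2,4-dienal (C16 dienal), via C16 triethoxy adduct 12 (not isolated)
Conditions: ethyl vinyl ether (1.1 equiv), ZnCl2 (cat., in EtOAc), 30–40 °C; then AcOH, NaOAc, H2O, 95 °C
Reagents that add atoms: water, O
Why: In the Müller-Cunradi–Pieroh enol ether condensation ZnCl2 ionises the acetal to an alkoxy-allyl cation that the enol ether attacks at the former carbonyl carbon (C10–C11 formed), and buffered hydrolysis with loss of ethanol should then give the thermodynamically preferred (E)-enal, with near-stoichiometric enol ether limiting telomer formation.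

Step 7
Reactants: 13 C16 dienal
Product: 14 (2E,4E)-1,1-diethoxy-4-methyl-6-[(R)-2,6,6-trimethylcyclohex-2-en-1-yl]hexa-2,4-diene (C16 diethyl acetal)
Conditions: HC(OEt)3 (1.2 equiv), EtOH, p-TsOH·H2O (cat.), 20 °C; NaOEt quench, evaporation
Reagents that add atoms: triethyl orthoformate, CCOC(OCC)OCC
Why: The same acid-catalysed acetalisation as in step 5 should apply to the dienal, the conjugated acetal being the thermodynamic product in the presence of the orthoformate.

Step 8
Reactants: 14 C16 diethyl acetal; 15 ethyl 1-propenyl ether (E/Z mixture)
Product: 17 (2E,4E,6E)-2,6-dimethyl-8-[(R)-2,6,6-trimethylcyclohex-2-en-1-yl]octa-2,4,6-trienal (C19 trienal), via C19 triethoxy adduct 16 (not isolated)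
Conditions: ethyl 1-propenyl ether (1.1 equiv), ZnCl2 (cat., in EtOAc), 30–40 °C; then AcOH, NaOAc, H2O, 95 °C
Reagents that add atoms: water, O
Why: A second Müller-Cunradi–Pieroh enol ether condensation should form C12–C13 by attack of the propenyl ether on the acetal carbon of the dienyl oxocarbenium ion and bring in C13, its methyl group and C14, and hydrolysis with loss of ethanol should give the (E)-configured 2-methyl enal.

Step 9
Reactants: 18 ethyne
Product: 19 ethyne bis(magnesium bromide)
Conditions: EtMgBr (2 equiv), Et2O, ethyne gas (limiting), 20–35 °C, 12–24 h; used directly as the ether suspension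
Reagents that add atoms: ethylmagnesium bromide, CC[Mg]Br
Why: Acid–base metallation of both C–H bonds of ethyne by the alkyl Grignard reagent with loss of ethane is known to give the bis-metallated reagent in ether when ethyne is the limiting component.

Step 10
Reactants: 17 C19 trienal (2 equivalents); 19 ethyne bis(magnesium bromide)
Product: 21 (2E,4E,6E,12E,14E,16E)-3,7,12,16-tetramethyl-1,18-bis[(1R)-2,6,6-trimethylcyclohex-2-en-1-yl]octadeca-2,4,6,12,14,16-hexaen-9-yne-8,11-diol (C40 alkyne-14,14'-diol; mixture at both carbinol carbons), via bis(bromomagnesium) alkoxide 20 (not isolated)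
Conditions: 19 (0.48 equiv), Et2O/CH2Cl2, 20–35 °C, 12 h; aq. NH4Cl
Reagents that add atoms: none
Why: Each carbon–magnesium bond of 19 adds to the carbonyl carbon of one molecule of 17 in a polar Grignard 1,2-addition, forming C14–C15 and then C14'–C15' and leaving the bis(magnesium alkoxide) 20, which aqueous NH4Cl protonates to 21; the closest known reaction type is the addition of the acetylene bis-Grignard reagent to two molecules of a polyene aldehyde. No ring is closed: the chain is joined in two directions at once, which is possible because the target has identical C1–C14 halves on both sides of the two-carbon unit C15=C15'. The two carbinol carbons C14 and C14' form without control as a mixture of configurations, which is accepted because both hydroxyl groups leave in step 11, while C6 and C6' are remote, non-conjugated methines that the weakly basic acetylide cannot touch. The step needs 1,2-addition instead of conjugate addition at C12, C10 or C8, and it needs the second addition to go to completion; the hard, charge-localised magnesium acetylide should secure the first, and a slight excess of 17 with long stirring of the two-phase mixture should secure the second. Enolisation should not compete because 17 has no α-hydrogen and its only vinylogous C–H (C7) is far too weakly acidic for an alkynyl Grignard reagent.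

Step 11
Reactants: 21 C40 alkyne-14,14'-diol
Product: 22 (6R,6'R)-15,15'-didehydro-ε,ε-carotene (all-E)
Conditions: HCl in EtOH (cat.), CH2Cl2, −10 to 20 °C, short contact; aq. NaHCO3; crystallisation
Reagents that add atoms: none
Why: In this acid-catalysed two-fold dehydration with allylic transposition (E1), ionisation of each allylic-propargylic C14–OH gives a cation spread over C14, C12, C10 and C8, and loss of a proton from the C7 methylene next to the cation end should install C7=C8 and the fully conjugated system under thermodynamic control, while C6 is not part of the cation and should keep its configuration.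

Step 12
Reactants: 22 (6R,6'R)-15,15'-didehydro-ε,ε-carotene
Product: 23 (6R,6'R,15Z)-ε,ε-carotene
Conditions: H2 (1 atm, stopped after 1.0 equiv), 5% Pd on CaCO3 poisoned with Pb(OAc)2, quinoline, toluene, 20 °C
Reagents that add atoms: none
Why: Lindlar semihydrogenation delivers one equivalent of hydrogen syn to the triple bond on the lead-poisoned palladium surface and should stop at the (15Z)-alkene, the poison and quinoline holding back reduction of the polyene double bonds.

Step 13
Reactants: 23 (6R,6'R,15Z)-ε,ε-carotene
Product: 24 (6R,6'R)-ε,ε-carotene (all-E; CNP0241650.1)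
Conditions: heptane suspension, 95 °C, N2, dark, 10–20 h; crystallisation
Reagents that add atoms: none
Why: Thermal Z-to-E isomerisation of the unhindered central cis double bond of a long polyene has a low barrier in the delocalised system and should converge on the all-E isomer, which is the thermodynamic and least soluble form and crystallises, without any reagent that could touch C6 or the ring double bonds.

**Compound list**
1 | menthyl chloroformate (one enantiomer; the structures do not show its hand) | CC1CCC(C(C1)OC(=O)Cl)C(C)C | starting material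
2 | menthyl carbazate, 2-isopropyl-5-methylcyclohexyl hydrazinecarboxylate | CC1CCC(C(C1)OC(=O)NN)C(C)C | intermediate
3 | racemic α-ionone | CC1=CCCC(C)(C)C1/C=C/C(C)=O | starting material
4 | menthyl carbazone of (R)-α-ionone (E at C=N) | CC1CCC(C(C1)OC(=O)N/N=C(C)/C=C/[C@H]2C(C)=CCCC2(C)C)C(C)C | intermediate
5 | (R)-α-ionone | CC1=CCCC(C)(C)[C@H]1/C=C/C(C)=O | intermediate
6 | ethyl chloroacetate | ClCC(=O)OCC | starting material
7 | ethyl 3-methyl-3-{(E)-2-[(R)-2,6,6-trimethylcyclohex-2-en-1-yl]ethenyl}oxirane-2-carboxylate (mixture at the oxirane carbons) | CC1=CCCC(C)(C)[C@H]1/C=C/C2(C)OC2C(=O)OCC | intermediate (not isolated)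
8 | sodium 3-methyl-3-{(E)-2-[(R)-2,6,6-trimethylcyclohex-2-en-1-yl]ethenyl}oxirane-2-carboxylate | CC1=CCCC(C)(C)[C@H]1/C=C/C2(C)OC2C(=O)[O-].[Na+] | intermediate (not isolated)
9 | (E)-2-methyl-4-[(R)-2,6,6-trimethylcyclohex-2-en-1-yl]but-2-enal (C14 enal) | CC1=CCCC(C)(C)[C@H]1C/C=C(C)/C=O | intermediate
10 | (E)-1,1-diethoxy-2-methyl-4-[(R)-2,6,6-trimethylcyclohex-2-en-1-yl]but-2-ene | CC1=CCCC(C)(C)[C@H]1C/C=C(C)/C(OCC)OCC | intermediate
11 | ethyl vinyl ether | C=COCC | starting material
12 | (E)-1,1,3-triethoxy-4-methyl-6-[(R)-2,6,6-trimethylcyclohex-2-en-1-yl]hex-4-ene (mixture at C3) | CC1=CCCC(C)(C)[C@H]1C/C=C(C)/C(OCC)CC(OCC)OCC | intermediate (not isolated)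
13 | (2E,4E)-4-methyl-6-[(R)-2,6,6-trimethylcyclohex-2-en-1-yl]hexa-2,4-dienal (C16 dienal) | CC1=CCCC(C)(C)[C@H]1C/C=C(C)/C=C/C=O | intermediate
14 | (2E,4E)-1,1-diethoxy-4-methyl-6-[(R)-2,6,6-trimethylcyclohex-2-en-1-yl]hexa-2,4-diene | CC1=CCCC(C)(C)[C@H]1C/C=C(C)/C=C/C(OCC)OCC | intermediate
15 | ethyl 1-propenyl ether (E/Z mixture) | CC=COCC | starting material
16 | (4E,6E)-1,1,3-triethoxy-2,6-dimethyl-8-[(R)-2,6,6-trimethylcyclohex-2-en-1-yl]octa-4,6-diene (mixture at C2 and C3) | CC1=CCCC(C)(C)[C@H]1C/C=C(C)/C=C/C(OCC)C(C)C(OCC)OCC | intermediate (not isolated)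
17 | (2E,4E,6E)-2,6-dimethyl-8-[(R)-2,6,6-trimethylcyclohex-2-en-1-yl]octa-2,4,6-trienal (C19 trienal) | CC1=CCCC(C)(C)[C@H]1C/C=C(C)/C=C/C=C(C)/C=O | intermediate
18 | ethyne | C#C | starting material
19 | ethyne bis(magnesium bromide) | Br[Mg]C#C[Mg]Br | intermediate
20 | bis(bromomagnesium) 8,11-dialkoxide of diol 21 | CC1=CCCC(C)(C)[C@H]1C/C=C(C)/C=C/C=C(C)/C(O[Mg]Br)C#CC(O[Mg]Br)/C(C)=C/C=C/C(C)=C/C[C@H]1C(C)=CCCC1(C)C | intermediate (not isolated)
21 | (2E,4E,6E,12E,14E,16E)-3,7,12,16-tetramethyl-1,18-bis[(1R)-2,6,6-trimethylcyclohex-2-en-1-yl]octadeca-2,4,6,12,14,16-hexaen-9-yne-8,11-diol (C40 alkyne-14,14'-diol, mixture at the carbinol carbons) | CC1=CCCC(C)(C)[C@H]1C/C=C(C)/C=C/C=C(C)/C(O)C#CC(O)/C(C)=C/C=C/C(C)=C/C[C@H]1C(C)=CCCC1(C)C | intermediate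
22 | (6R,6'R)-15,15'-didehydro-ε,ε-carotene (all-E) | CC1=CCCC(C)(C)[C@H]1/C=C/C(C)=C/C=C/C(C)=C/C#C/C=C(C)/C=C/C=C(C)/C=C/[C@H]1C(C)=CCCC1(C)C | intermediate
23 | (6R,6'R,15Z)-ε,ε-carotene | CC1=CCCC(C)(C)[C@H]1/C=C/C(C)=C/C=C/C(C)=C/C=C\C=C(C)\C=C\C=C(C)\C=C\[C@H]1C(C)=CCCC1(C)C | intermediate
24 | (6R,6'R)-ε,ε-carotene (all-E) | CC1=CCCC(C)(C)[C@H]1/C=C/C(C)=C/C=C/C(C)=C/C=C/C=C(C)/C=C/C=C(C)/C=C/[C@H]1C(C)=CCCC1(C)C | target

**Step count**
Total: 13 steps. Longest linear sequence: 12 steps (steps 1–8 and 10–13, from 1); step 9 is a one-step side branch.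

**Steps most likely to fail**

1. Step 11. The acid may move the ring double bond into conjugation (ε to β end group), erode the C6 configuration through extended cations, or stop at partial dehydration. The fallback separates the transposition from the elimination and sets out from 21. HBr (2.2 equiv) in CH2Cl2 at −40 °C should convert both carbinols by SN1' substitution with allylic transposition into 8,8'-dibromo-7,8,7',8'-tetrahydro-15,15'-didehydro-ε,ε-carotene F1. Without warming, F1 is treated with DBU (−20 to 0 °C), and E2 loss of HBr across C7–C8 and C7'–C8' under basic conditions gives 22, where the route is rejoined.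

2. Step 4. The alkoxide may remove the γ-proton at C6 of the enone (racemisation, drift towards β-ionone), and retro-aldol or ester condensation may cut the yield. The fallback sets out from 5. A Wittig methoxymethylenation with the ylide made from Ph3P(CH2OMe)Cl and NaN(SiMe3)2 (THF, −78 to 0 °C, no free alkoxide) should give the methyl dienol ether 1-methoxy-2-methyl-4-[(R)-2,6,6-trimethylcyclohex-2-en-1-yl]buta-1,3-diene F2. Hydrolysis of F2 with aqueous oxalic acid in THF protonates C7 and releases the conjugated enal 9, where the route is rejoined.

3. Step 10. The sparingly soluble bis-Grignard reagent may stop after one addition, because the mono-adduct separates as an insoluble magnesium alkoxide acetylide. The fallback makes the same two bonds one at a time and sets out from 17. Commercial ethynylmagnesium bromide (THF, 0 °C; aq. NH4Cl) should give the C21 alkynol (4E,6E,8E)-4,8-dimethyl-10-[(R)-2,6,6-trimethylcyclohex-2-en-1-yl]deca-4,6,8-trien-1-yn-3-ol F3. Two equivalents of EtMgBr in THF at 40 °C turn F3 into the soluble bromomagnesium alkoxide acetylide F4, which adds to a second equivalent of 17 to give 20; the route is rejoined there and work-up gives 21.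

**Further compounds**
F1 | step 11 | (3E,5E,7E,11E,13E,15E)-2,17-dibromo-3,7,12,16-tetramethyl-1,18-bis[(1R)-2,6,6-trimethylcyclohex-2-en-1-yl]octadeca-3,5,7,11,13,15-hexaen-9-yne (8,8'-dibromide, mixture at the C–Br carbons) | CC1=CCCC(C)(C)[C@H]1CC(Br)/C(C)=C/C=C/C(C)=C/C#C/C=C(C)/C=C/C=C(C)/C(Br)C[C@H]1C(C)=CCCC1(C)C
F2 | step 4 | (3E)-1-methoxy-2-methyl-4-[(R)-2,6,6-trimethylcyclohex-2-en-1-yl]buta-1,3-diene (E/Z at the enol ether) | CC1=CCCC(C)(C)[C@H]1/C=C/C(C)=COC
F3 | step 10 | (4E,6E,8E)-4,8-dimethyl-10-[(R)-2,6,6-trimethylcyclohex-2-en-1-yl]deca-4,6,8-trien-1-yn-3-ol (mixture at C3) | CC1=CCCC(C)(C)[C@H]1C/C=C(C)/C=C/C=C(C)/C(O)C#C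
F4 | step 10 | bromomagnesium alkoxide and bromomagnesium acetylide of F3 | CC1=CCCC(C)(C)[C@H]1C/C=C(C)/C=C/C=C(C)/C(O[Mg]Br)C#C[Mg]Br
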